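Slowness in the west flask can be read in two ways, and readings taken later than 120 s can tell them apart.

- west: solid substrate 0.20 M; the very flask that is asked about, followed so far
- flask: solid substrate 0.20 M; time 4.0 min

west run (percent of the solid substrate charged)

| time / s | product / % | starting material / % |
|---|---|---|
| 25.0 | 0.7 | 11.5 |
| 50.0 | 2.3 | 15.7 |
| 80.0 | 4.8 | 18.6 |
| 90.0 | 4.8 | 19.2 |
| 120 | 7.3 | 21.8 |

(scatter of a reading: 0.5 percentage points)

- percentages count the solid substrate that a species holds: one product counts as two
- solid, in amounts per volume of the solution: solid substrate
- reactions considered so far: 2 starting material <-> product; solid substrate <-> starting material; starting material <-> dormant form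
- at the start none of the solid substrate is in solution
- starting material means what is dissolved; the solid is not counted in it

- amount of product at 4.0 min, in percent of the solid substrate charged
- concentration of starting material in solution at 4.0 min, in percent of saturation

Two people argue over this flask. The second of them reckons in concentrations, not percentages. [A] is starting material and [P] is product, and one product counts as two, so [P] takes half its percentage of the charge c.

The first says the coupling of starting material is slow and one-way. Product gained 5 percentage points from 50.0 s to 120 s, and starting material was still climbing, so product should keep gaining. Hers is the forecast: “Product growth fits second order”, with 22% of product and 72% of saturation.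

The second says the slowness lies in the dissolving, and product merely follows starting material. Her number is 3.84 M⁻¹ at 120 s: the coupling quotient Q, which is [P] divided by [A] squared, the reaction quotient. As readings, it was 2.33 M⁻¹ at 50.0 s and 3.47 M⁻¹ at 80.0 s, so it looks to be levelling. If Q holds, product in percent is 2 Q [A] [A] over c.

Starting material rose 6.1 points over that span. She lets its pace halve, which gives 27.0% at 4.0 min and product near 11.2%. This reckoning is hers and differs from the forecast. The thing to watch is Q: flat, or still climbing.

The flask gives 12.7% of product and 73.1% of saturation, so the forecast's saturation stands and its product is 9.3 points too high.

    2 starting material ⇌ product (K = 3.97 M⁻¹, k = 0.192 M⁻¹ s⁻¹)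
    solid substrate ⇌ starting material, rate k2*(cs2 - [starting material]) while solid is left; crystals form when [starting material] > cs2 (solubility = 0.0800 M, k = 0.0175 s⁻¹)
    starting material ⇌ dormant form (K = 1.59, k = 0.0220 s⁻¹)

The relaxation half-life of the coupling, both ways together, is 0.124 min at 4.00 min, short against the run's 4.0 min, while at 0.400 min this flask stood at a Q of 1.43 M⁻¹, and in that early stretch the forecast's one-way growth is the right view. At 4.00 min this flask holds a Q of 3.71 M⁻¹, and in the neighbour charged with 0.12 M, the Q read at 120 s and its 34.7% of starting material give 11.1% of product against the 11.7% it holds.

(The readings were generated by integration with constants of no real substance; the scatter is artificial.)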